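**Strategy.** Ring A is disconnected across C1–C10 and C4–C5, so that everything rests on one enantioselective Diels–Alder reaction between a 2-silyloxy diene (C1–C4 with the C4 gem-dimethyl group and the C3 oxygen) and an (E)-2-methyl-2-enal (C5=C10 carrying C20, C9 and C6). The step exploits two features: ring A is a cyclohexane whose C2/C3 oxygen pair is a masked C2=C3 enol ether, and the trans H-5/CH3-20 relationship across C5–C10 is the image of an E-trisubstituted alkene. One operation closes ring A and sets C5 and the quaternary C10; ring B then follows by metathesis at C7=C8, and the side chain by hydroboration and B-alkyl coupling at C11–C12.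

Key step: step 4

Remark: atoms are numbered as in labdanes (C1–C10 decalin, C11–C16 side chain, C17 on C8, C18/C19 on C4, C20 on C10); compounds 1 and 11 are taken to be catalogue chemicals.

**Step 1**
Reactants: 1 4-methylpent-1-en-3-one
Product: 2 4-methyl-3-[(triisopropylsilyl)oxy]penta-1,3-diene
Conditions: TIPSOTf, Et3N, CH2Cl2, −78 to 0 °C
Reagents that add atoms: triisopropylsilyl trifluoromethanesulfonate, CC(C)[Si](C(C)C)(C(C)C)OS(=O)(=O)C(F)(F)F
Why: Silyl enol ether formation by soft enolisation is regiospecific because the isopropyl methine is the only enolisable position of the vinyl ketone, so the tetrasubstituted 2-silyloxy diene should form.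

**Step 2**
Reactants: 3 2-methyl-2-vinyloxirane (racemic)
Product: 4 (2E)-2-methylhexa-2,5-dien-1-ol
Conditions: CH2=CHMgBr, CuBr·SMe2 (10 mol %), THF, −40 to 0 °C; aqueous work-up
Reagents that add atoms: vinylmagnesium bromide, C=C[Mg]Br
Why: Copper-catalysed SN2′ opening of the vinyl epoxide by the Grignard reagent should give the skipped dienol, with the E-trisubstituted alkene arising from the s-trans conformer of the vinyloxirane (any Z isomer is removed by chromatography).

**Step 3**
Reactants: 4 (2E)-2-methylhexa-2,5-dien-1-ol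
Product: 5 (2E)-2-methylhexa-2,5-dienal
Conditions: MnO2, CH2Cl2, 20 °C
Reagents that add atoms: none
Why: Neutral allylic oxidation with MnO2 should give the enal without isomerising the skipped 5,6-double bond into conjugation.

**Step 4**
Reactants: 2 4-methyl-3-[(triisopropylsilyl)oxy]penta-1,3-diene, 5 (2E)-2-methylhexa-2,5-dienal
Product: 6 (1S,6S)-1,5,5-trimethyl-6-(prop-2-en-1-yl)-4-[(triisopropylsilyl)oxy]cyclohex-3-ene-1-carbaldehyde
Conditions: (R)-1-(2-methylphenyl)-3,3-diphenyltetrahydro-1H,3H-pyrrolo[1,2-c][1,3,2]oxazaborole (20 mol %), HNTf2 (16 mol %), CH2Cl2, −78 to −40 °C; Et3N quench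
Reagents that add atoms: none
Why: The boron-bound, s-trans enal 5 (LUMO lowered by the cationic oxazaborolidinium) and the electron-rich 2-silyloxy diene 2 should combine in a concerted, asynchronous normal-demand [4+2] cycloaddition that forms C4–C5 (leading bond, silyl enol ether carbon to the enal β-carbon) and C1–C10 together; the closest known reaction type is the oxazaborolidinium-catalysed enantioselective Diels–Alder reaction of α-substituted enals with 2-silyloxybutadienes. Ring A is the only ring closed, by an intermolecular suprafacial–suprafacial [4πs+2πs] closure of a six-membered carbocycle. The relative configuration of C5 and C10 (H-5 trans to CH3-20, allyl trans to CHO) is dictated by the E geometry of 5 through suprafacial addition, and because neither diene terminus is stereogenic there is no endo/exo issue. The absolute configuration is set by the catalyst: the formyl C–H···O contact and stacking of the enal on the neighbouring phenyl group should leave only the Si face at C2 of the enal (C10) open, which is the sense expected for the R catalyst. The regiochemistry needed is secured electronically by the C3 silyloxy group, which makes the gem-dimethyl carbon C4 the nucleophilic terminus (para rule), and sterically because it keeps the quaternary carbons C4 and C10 apart. Chemoselectivity for the conjugated alkene over the isolated allyl double bond follows from activation of the enal only.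

**Step 5**
Reactants: 6 (1S,6S)-1,5,5-trimethyl-6-(prop-2-en-1-yl)-4-[(triisopropylsilyl)oxy]cyclohex-3-ene-1-carbaldehyde
Product: 7 1-[(1S,6R)-1,5,5-trimethyl-6-(prop-2-en-1-yl)-4-[(triisopropylsilyl)oxy]cyclohex-3-en-1-yl]-2-methylprop-2-en-1-ol (both carbinol epimers; ring arranged as in 6)
Conditions: CH2=C(CH3)MgBr, THF, −78 to 0 °C; aqueous work-up
Reagents that add atoms: isopropenylmagnesium bromide, CC(=C)[Mg]Br
Why: Grignard 1,2-addition to the non-enolisable neopentyl aldehyde brings in C8 and C17; the new carbinol centre is inconsequential because it is oxidised in step 6.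

**Step 6**
Reactants: 7 the allylic alcohol from step 5
Product: 8 1-[(1S,6S)-1,5,5-trimethyl-6-(prop-2-en-1-yl)-4-[(triisopropylsilyl)oxy]cyclohex-3-en-1-yl]-2-methylprop-2-en-1-one
Conditions: Dess–Martin periodinane, NaHCO3, CH2Cl2, 0 to 20 °C
Reagents that add atoms: none
Why: Buffered Dess–Martin oxidation should convert the allylic alcohol into the isopropenyl ketone while sparing the silyl enol ether.

**Step 7**
Reactants: 8 the isopropenyl ketone from step 6
Product: 9 (4aS,8aS)-2,5,5,8a-tetramethyl-6-[(triisopropylsilyl)oxy]-4a,5,8,8a-tetrahydronaphthalen-1(4H)-one (trans-fused; 9-oxo, C7=C8 and C2=C3 in labdane numbering)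
Conditions: second-generation Grubbs catalyst RuCl2(=CHPh)(H2IMes)(PCy3) (5 mol %), CH2Cl2, 40 °C
Reagents that add atoms: none
Why: Ring-closing metathesis between the allyl and isopropenyl termini should close the six-membered ring B with the C7=C8(CH3) alkene, helped by the quaternary C10 (Thorpe–Ingold effect); the trans ring fusion is already fixed.

**Step 8**
Reactants: 9 the bicyclic enone from step 7
Product: 10 (4aR,8aS)-2,5,5,8a-tetramethyl-1-methylidene-6-[(triisopropylsilyl)oxy]-1,4,4a,5,8,8a-hexahydronaphthalene (C9=C11 exocyclic)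
Conditions: Ph3PCH3Br, KOtBu, toluene, 80 °C
Reagents that add atoms: methyltriphenylphosphonium bromide, C[P+](c1ccccc1)(c1ccccc1)c1ccccc1.[Br-]
Why: Wittig methylenation of the ketone, which cannot enolise towards C10, installs C11 as an exocyclic methylene, as is known for hindered 2,6,6-trisubstituted cyclohexenones.

**Step 9**
Reactants: 11 (R)-4-methyldihydrofuran-2(3H)-one
Product: 12 methyl (R)-4-bromo-3-methylbutanoate
Conditions: HBr, MeOH, 0 to 20 °C
Reagents that add atoms: hydrogen bromide, Br; methanol, CO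
Why: Acid-mediated lactone opening by bromide at the O–CH2 carbon with Fischer esterification gives the C12–C16 fragment without touching the stereocentre, which is β to the carbonyl.

**Step 10**
Reactants: 10 the exocyclic diene from step 8, 12 methyl (R)-4-bromo-3-methylbutanoate
Product: 14 methyl (13S)-3-[(triisopropylsilyl)oxy]labda-2,7-dien-15-oate, via B-alkyl-9-BBN borane 13 (not isolated)
Conditions: 9-borabicyclo[3.3.1]nonane (9-BBN), THF, 0 to 20 °C; then 12, Pd(OAc)2 (4 mol %), PCy3 (8 mol %), K3PO4·H2O, THF, 20 °C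
Reagents that add atoms: none
Why: 9-BBN should add anti-Markovnikov to the terminal C11 methylene from the α face opposite the axial C20 methyl (setting 9α-H), and the B-alkyl sp3–sp3 Suzuki–Miyaura coupling with the primary bromide then joins C11–C12 while leaving C13 and the ester untouched.

**Step 11**
Reactants: 14 methyl (13S)-3-[(triisopropylsilyl)oxy]labda-2,7-dien-15-oate
Product: 16 methyl (13S)-2α-hydroxy-3-oxolabd-7-en-15-oate, via 2α,3α-epoxy silyl ether 15 (not isolated)
Conditions: dimethyldioxirane, acetone/CH2Cl2, −78 °C; then HF·pyridine, THF, 0 °C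
Reagents that add atoms: dimethyldioxirane, CC1(C)OO1
Why: In this Rubottom oxidation the silyl enol ether is by far the most electron-rich alkene and should be epoxidised from the α face, opposite the axial 4β- and 10β-methyl groups, so that fluoride unmasks the equatorial (also thermodynamically preferred) 2α-hydroxy ketone.

**Step 12**
Reactants: 16 methyl (13S)-2α-hydroxy-3-oxolabd-7-en-15-oate
Product: 17 methyl (13S)-2α,3α-dihydroxylabd-7-en-15-oate
Conditions: LiBH(s-Bu)3 (3 equiv), THF, −78 °C; then H2O
Reagents that add atoms: none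
Why: The bulky trialkylborohydride should attack the C3 ketone along the equatorial trajectory (steric approach control) to give the axial 3α-alcohol cis to the 2α-hydroxyl, while the methyl ester is inert at −78 °C.

**Step 13**
Reactants: 17 methyl (13S)-2α,3α-dihydroxylabd-7-en-15-oate
Product: 18 methyl (13S)-2α-acetoxy-3α-hydroxylabd-7-en-15-oate (CNP0571009.1)
Conditions: Ac2O (1.1 equiv), pyridine, CH2Cl2, 0 °C
Reagents that add atoms: acetic anhydride, CC(=O)OC(C)=O
Why: Selective acylation should occur at the equatorial C2 hydroxyl, because the axial C3 hydroxyl is neopentyl and shielded by the C4 gem-dimethyl group.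

**Compound list**

1 | 4-methylpent-1-en-3-one | C=CC(=O)C(C)C | starting material
2 | 4-methyl-3-[(triisopropylsilyl)oxy]penta-1,3-diene | C=CC(O[Si](C(C)C)(C(C)C)C(C)C)=C(C)C | intermediate
3 | 2-methyl-2-vinyloxirane (racemic) | CC1(C=C)CO1 | starting material
4 | (2E)-2-methylhexa-2,5-dien-1-ol | OC/C(C)=C/CC=C | intermediate
5 | (2E)-2-methylhexa-2,5-dienal | O=C/C(C)=C/CC=C | intermediate
6 | (1S,6S)-1,5,5-trimethyl-6-(prop-2-en-1-yl)-4-[(triisopropylsilyl)oxy]cyclohex-3-ene-1-carbaldehyde | O=C[C@@]1(C)CC=C(O[Si](C(C)C)(C(C)C)C(C)C)C(C)(C)[C@@H]1CC=C | intermediate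
7 | 1-[(1S,6R)-1,5,5-trimethyl-6-(prop-2-en-1-yl)-4-[(triisopropylsilyl)oxy]cyclohex-3-en-1-yl]-2-methylprop-2-en-1-ol (carbinol epimers) | C=C(C)C(O)[C@@]1(C)CC=C(O[Si](C(C)C)(C(C)C)C(C)C)C(C)(C)[C@@H]1CC=C | intermediate
8 | 1-[(1S,6S)-1,5,5-trimethyl-6-(prop-2-en-1-yl)-4-[(triisopropylsilyl)oxy]cyclohex-3-en-1-yl]-2-methylprop-2-en-1-one | C=C(C)C(=O)[C@@]1(C)CC=C(O[Si](C(C)C)(C(C)C)C(C)C)C(C)(C)[C@@H]1CC=C | intermediate
9 | (4aS,8aS)-2,5,5,8a-tetramethyl-6-[(triisopropylsilyl)oxy]-4a,5,8,8a-tetrahydronaphthalen-1(4H)-one | O=C1C(C)=CC[C@H]2C(C)(C)C(O[Si](C(C)C)(C(C)C)C(C)C)=CC[C@]12C | intermediate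
10 | (4aR,8aS)-2,5,5,8a-tetramethyl-1-methylidene-6-[(triisopropylsilyl)oxy]-1,4,4a,5,8,8a-hexahydronaphthalene | C=C1C(C)=CC[C@H]2C(C)(C)C(O[Si](C(C)C)(C(C)C)C(C)C)=CC[C@]12C | intermediate
11 | (R)-4-methyldihydrofuran-2(3H)-one | O=C1C[C@@H](C)CO1 | starting material
12 | methyl (R)-4-bromo-3-methylbutanoate | COC(=O)C[C@@H](C)CBr | intermediate
13 | 11-(9-borabicyclo[3.3.1]nonan-9-yl)-3-[(triisopropylsilyl)oxy]-12,13,14,15,16-pentanorlabda-2,7-diene (9α-H) | C(B3C4CCCC3CCC4)[C@H]1C(C)=CC[C@H]2C(C)(C)C(O[Si](C(C)C)(C(C)C)C(C)C)=CC[C@]12C | intermediate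
14 | methyl (13S)-3-[(triisopropylsilyl)oxy]labda-2,7-dien-15-oate | COC(=O)C[C@@H](C)CC[C@H]1C(C)=CC[C@H]2C(C)(C)C(O[Si](C(C)C)(C(C)C)C(C)C)=CC[C@]12C | intermediate
15 | methyl (13S)-2α,3α-epoxy-3β-[(triisopropylsilyl)oxy]labd-7-en-15-oate | COC(=O)C[C@@H](C)CC[C@H]1C(C)=CC[C@H]2C(C)(C)[C@]3(O[Si](C(C)C)(C(C)C)C(C)C)O[C@@H]3C[C@]12C | intermediate
16 | methyl (13S)-2α-hydroxy-3-oxolabd-7-en-15-oate | COC(=O)C[C@@H](C)CC[C@H]1C(C)=CC[C@H]2C(C)(C)C(=O)[C@H](O)C[C@]12C | intermediate
17 | methyl (13S)-2α,3α-dihydroxylabd-7-en-15-oate | COC(=O)C[C@@H](C)CC[C@H]1C(C)=CC[C@H]2C(C)(C)[C@H](O)[C@H](O)C[C@]12C | intermediate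
18 | methyl (13S)-2α-acetoxy-3α-hydroxylabd-7-en-15-oate (CNP0571009.1) | COC(=O)C[C@@H](C)CC[C@H]1C(C)=CC[C@H]2C(C)(C)[C@H](O)[C@H](OC(C)=O)C[C@]12C | target

**Step count and risks**

Total step count: 13. Longest linear sequence: 11 steps (3 → 4 → 5 → 6 → 7 → 8 → 9 → 10 → 14 → 16 → 17 → 18; steps 2–8 and 10–13).

Steps most likely to fail:

1. Step 4. The cycloaddition may be too slow at the Z-methyl-substituted diene terminus, so that 1,2-addition of the silyl enol ether to the activated aldehyde, a stepwise Michael path that loses the alkene geometry, or weak facial discrimination takes over. If the facial sense proves opposite to the model, the S catalyst is used instead. Fallback, from 2 and 5 back to 6: the two are heated without acid (toluene, 130 °C, sealed tube, BHT) to the racemic adduct, which is 6 together with its mirror image, the (1R,6R)-aldehyde F1. Condensation with (1S,2S)-N,N'-dimethyl-1,2-diphenylethane-1,2-diamine (MgSO4, Et2O) should give the (4S,5S)-imidazolidine of 6 F2 and the diastereomeric imidazolidine of the mirror-image aldehyde F3. These are separated by chromatography, and brief two-phase hydrolysis of F2 (dilute aqueous oxalic acid/Et2O, 0 °C) returns 6.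

2. Step 10. With both partners β-branched, transmetalation may be slow and β-hydride elimination or protodeboronation may consume the alkylpalladium and alkylborane intermediates. Fallback, from borane 13 back to 14: oxidation (NaBO3·4H2O, THF/H2O) should give the C11 alcohol F4, and CBr4/PPh3 (Appel reaction) the C11 bromide F5. Magnesium in THF converts F5 into the Grignard reagent F6, which is alkylated with 12 under copper catalysis (CuCl2, N-methylpyrrolidinone, THF, 0 °C) to give 14.

3. Step 8. The basic ylide may deprotonate the enone at C6 (γ-position) or fail to add to the carbonyl flanked by the quaternary C10. Fallback, from 9 back to 10 (Peterson olefination): addition of Me3SiCH2MgCl in the presence of CeCl3 (THF, −78 to 0 °C) should give the β-hydroxysilane F7, and KH in THF eliminates it to 10.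

**Further compounds**

F1 | step 4 | (1R,6R)-1,5,5-trimethyl-6-(prop-2-en-1-yl)-4-[(triisopropylsilyl)oxy]cyclohex-3-ene-1-carbaldehyde | O=C[C@]1(C)CC=C(O[Si](C(C)C)(C(C)C)C(C)C)C(C)(C)[C@H]1CC=C
F2 | step 4 | (4S,5S)-1,3-dimethyl-4,5-diphenylimidazolidin-2-yl aminal of 6 | CN1[C@@H](c2ccccc2)[C@H](c2ccccc2)N(C)C1[C@@]3(C)CC=C(O[Si](C(C)C)(C(C)C)C(C)C)C(C)(C)[C@@H]3CC=C
F3 | step 4 | (4S,5S)-1,3-dimethyl-4,5-diphenylimidazolidin-2-yl aminal of F1 | CN1[C@@H](c2ccccc2)[C@H](c2ccccc2)N(C)C1[C@]3(C)CC=C(O[Si](C(C)C)(C(C)C)C(C)C)C(C)(C)[C@H]3CC=C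
F4 | step 10 | 3-[(triisopropylsilyl)oxy]-12,13,14,15,16-pentanorlabda-2,7-dien-11-ol | OC[C@H]1C(C)=CC[C@H]2C(C)(C)C(O[Si](C(C)C)(C(C)C)C(C)C)=CC[C@]12C
F5 | step 10 | 11-bromo-3-[(triisopropylsilyl)oxy]-12,13,14,15,16-pentanorlabda-2,7-diene | BrC[C@H]1C(C)=CC[C@H]2C(C)(C)C(O[Si](C(C)C)(C(C)C)C(C)C)=CC[C@]12C
F6 | step 10 | C11 magnesium bromide derived from F5 | Br[Mg]C[C@H]1C(C)=CC[C@H]2C(C)(C)C(O[Si](C(C)C)(C(C)C)C(C)C)=CC[C@]12C
F7 | step 8 | 2,5,5,8a-tetramethyl-6-[(triisopropylsilyl)oxy]-1-[(trimethylsilyl)methyl]-1,4,4a,5,8,8a-hexahydronaphthalen-1-ol (ring fusion as in 9, carbinol centre either way) | C[Si](C)(C)CC1(O)C(C)=CC[C@H]2C(C)(C)C(O[Si](C(C)C)(C(C)C)C(C)C)=CC[C@]12C
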